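**Retrosynthetic overview**
- The target (an ent-labd-7-ene with equatorial 2-OAc and axial 3-OH) comes from its 3-ketone by equatorial hydride delivery; the ketone comes from the 3-epimeric (equatorial) alcohol by oxidation.
- That alcohol comes from an acyclic epoxy diene sulfone in one radical cascade: ring A closes by the C4–C5 bond (gem-dimethyl carbon to ring-fusion CH), ring B by C9–C10, and loss of PhSO2 from C7 fixes the C7=C8 alkene.
- Enabling feature: the C3–C4 oxirane (tertiary C4–O bond, 1,5 to the C5=C10 E-alkene) as radical source, and the C8=C9 E-alkene flanked by the C7 allylic sulfone as acceptor and leaving group. The C2 acetate and C3 oxygen act as equatorial control elements in the chair–chair array.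
- The acyclic precursor comes from C6–C7 sulfone alkylation of an (S)-citronellol-derived allyl sulfone (C13) with an epoxy allyl bromide. The bromide comes from an asymmetric vinylogous Mukaiyama aldol (C1–C2 bond, C2 centre) and a hydroxyl-directed threo epoxidation (C3).
- Ring order: oxirane first (step 3), then rings A and B together (step 14).

Key step: step 14

Remarks on the chemistry:
- The target is read as (2S,3R,5S,9R,10S,13S)-2,15-diacetoxylabd-7-en-3-ol (ent-labdane series, trans-decalin). Labdane numbers are also used for the acyclic intermediates: C15 oxygenated CH2, C13 methyl-bearing CH, C9=C8, C7 sulfone carbon, C6, C5=C10, C1, C2 carbinol, C3–C4 oxirane.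
- The sulfone-bearing C7 of the coupled intermediates forms as an epimer mixture and is destroyed in step 14, so it is left undefined in the SMILES.
- Cyclopentadienyl ligands are written as σ-bonded C5H5 rings in SMILES.

**Route**

Step 1
Reactants: 1 ethyl 3-methylbut-2-enoate
Product: 2 tert-butyl[(1-ethoxy-3-methylbuta-1,3-dien-1-yl)oxy]dimethylsilane (silyl dienol ether)
Conditions: LiN(i-Pr)2, THF, −78 °C; then TBSCl, DMPU, −78 °C to rt
Reagents that add atoms: tert-butyldimethylsilyl chloride, CC(C)(C)[Si](C)(C)Cl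
Why: Kinetic γ-deprotonation of the senecioate and O-silylation of the extended enolate is the standard entry to vinylogous Mukaiyama donors, and no stereocentre is formed.

Step 2
Reactants: 2 silyl dienol ether; 3 3-methylbut-2-enal
Product: 4 ethyl (2E,5S)-5-hydroxy-3,7-dimethylocta-2,6-dienoate
Conditions: SiCl4 (1.1 equiv), binaphthyldiamine-derived chiral bisphosphoramide (5 mol %, the antipode that directs Si-face attack), i-Pr2NEt (10 mol %), CH2Cl2, −78 °C; aq. NaHCO3
Reagents that add atoms: none
Why: In this Lewis-base-activated SiCl4 vinylogous Mukaiyama aldol the enal is bound to the chiral phosphoramide–SiCl3 cation and is attacked on its Si face by the γ-carbon of the dienol ether, which sets the 5S carbinol (C2) and gives the E-enoate.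

Step 3
Reactants: 4 ethyl (2E,5S)-5-hydroxy-3,7-dimethylocta-2,6-dienoate
Product: 5 ethyl (2E,5S)-5-[(2R)-3,3-dimethyloxiran-2-yl]-5-hydroxy-3-methylpent-2-enoate (threo epoxy alcohol)
Conditions: mCPBA (1.1 equiv), NaHCO3, CH2Cl2, 0 °C
Reagents that add atoms: 3-chloroperbenzoic acid, OOC(=O)c1cccc(Cl)c1
Why: In this hydroxyl-directed peracid epoxidation, A(1,3) strain with the cis methyl of the isopropylidene group holds the carbinol C–H in the alkene plane, so the hydrogen-bonded peracid adds syn to the hydroxyl and gives the threo (5S,2′R) oxirane (C3), while the electron-poor enoate alkene does not react.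

Step 4
Reactants: 5 threo epoxy alcohol
Product: 6 ethyl (2E,5S)-5-[(tert-butyldimethylsilyl)oxy]-5-[(2R)-3,3-dimethyloxiran-2-yl]-3-methylpent-2-enoate
Conditions: TBSCl, imidazole, DMAP (cat.), DMF, rt
Reagents that add atoms: tert-butyldimethylsilyl chloride, CC(C)(C)[Si](C)(C)Cl
Why: Silylation of the secondary alcohol under neutral conditions leaves the oxirane intact and blocks Payne rearrangement and O-alkylation in the basic steps that follow.

Step 5
Reactants: 6 silyl ether ester
Product: 7 (2E,5S)-5-[(tert-butyldimethylsilyl)oxy]-5-[(2R)-3,3-dimethyloxiran-2-yl]-3-methylpent-2-en-1-ol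
Conditions: i-Bu2AlH (2.2 equiv), CH2Cl2, −78 °C; aq. KNaC4H4O6 (potassium sodium tartrate)
Reagents that add atoms: none
Why: 1,2-Reduction of the enoate by i-Bu2AlH at −78 °C gives the E-allylic alcohol much faster than the hindered trisubstituted oxirane is opened.

Step 6
Reactants: 7 allylic alcohol
Product: 9 (2R)-2-[(1S,3E)-5-bromo-1-[(tert-butyldimethylsilyl)oxy]-3-methylpent-3-en-1-yl]-3,3-dimethyloxirane, via allylic mesylate 8 (not isolated)
Conditions: MsCl, Et3N, CH2Cl2, −40 °C; then LiBr, THF, 0 °C
Reagents that add atoms: methanesulfonyl chloride, CS(=O)(=O)Cl (mesyl group in 8 only); lithium bromide, [Li+].[Br-] (bromine in 9)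
Why: Mesylation and SN2 displacement by bromide at the primary allylic carbon proceed without acid, so the oxirane, the silyl ether and the E-alkene are kept.

Step 7
Reactants: 10 (S)-citronellol
Product: 11 tert-butyl{[(3S)-3,7-dimethyloct-6-en-1-yl]oxy}dimethylsilane
Conditions: TBSCl, imidazole, DMF, rt
Reagents that add atoms: tert-butyldimethylsilyl chloride, CC(C)(C)[Si](C)(C)Cl
Why: Silylation of the primary alcohol gives a base-stable ether, and the C13 centre is taken unchanged from the chiral pool.

Step 8
Reactants: 11 citronellyl silyl ether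
Product: 12 (2E,6S)-8-[(tert-butyldimethylsilyl)oxy]-2,6-dimethyloct-2-en-1-ol
Conditions: SeO2 (0.3 equiv), t-BuOOH, salicylic acid (cat.), CH2Cl2, rt
Reagents that add atoms: selenium dioxide, O=[Se]=O (catalytic oxygen carrier); tert-butyl hydroperoxide, CC(C)(C)OO (terminal oxygen source)
Why: SeO2 allylic oxidation (ene reaction, then [2,3]-sigmatropic shift) hydroxylates the E-methyl of the isopropylidene terminus selectively and so creates C7 as an E-allylic alcohol.

Step 9
Reactants: 12 E-allylic alcohol
Product: 13 {[(3S,6E)-8-bromo-3,7-dimethyloct-6-en-1-yl]oxy}(tert-butyl)dimethylsilane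
Conditions: CBr4, PPh3, CH2Cl2, −20 to 0 °C
Reagents that add atoms: carbon tetrabromide, BrC(Br)(Br)Br
Why: The Appel reaction converts the primary allylic alcohol into the bromide under neutral conditions without allylic transposition or loss of the silyl ether.

Step 10
Reactants: 13 allylic bromide
Product: 14 tert-butyl{[(3S,6E)-3,7-dimethyl-8-(phenylsulfonyl)oct-6-en-1-yl]oxy}dimethylsilane
Conditions: PhSO2Na, DMF, rt
Reagents that add atoms: sodium benzenesulfinate, [Na+].[O-]S(=O)c1ccccc1
Why: S-Alkylation of the sulfinate by SN2 at the primary allylic bromide gives the thermodynamically preferred E-allyl sulfone.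

Step 11
Reactants: 14 allyl sulfone; 9 epoxy allyl bromide
Product: 16 (2R)-2-[(1S,3E,6RS,7E,11S)-1,13-bis[(tert-butyldimethylsilyl)oxy]-3,7,11-trimethyl-6-(phenylsulfonyl)trideca-3,7-dien-1-yl]-3,3-dimethyloxirane, via lithiated sulfone 15 (not isolated)
Conditions: n-BuLi (1.05 equiv), THF, −78 °C; then 9, −78 to −40 °C
Reagents that add atoms: n-butyllithium, [Li]CCCC (lithium in 15 only)
Why: α-Alkylation of the sulfonyl-stabilised allyl anion with the allylic bromide forms the C6–C7 bond with both E-alkenes retained and is much faster than attack on the trisubstituted oxirane.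

Step 12
Reactants: 16 bis-silyl epoxy sulfone
Product: 17 (1S,3E,6RS,7E,11S)-1-[(2R)-3,3-dimethyloxiran-2-yl]-3,7,11-trimethyl-6-(phenylsulfonyl)trideca-3,7-diene-1,13-diol
Conditions: Bu4NF (3 equiv), AcOH (3 equiv), THF, rt
Reagents that add atoms: none
Why: Acetic-acid-buffered fluoride cleaves both Si–O bonds while keeping the C2 alkoxide protonated, so no Payne rearrangement of the epoxy alcohol takes place.

Step 13
Reactants: 17 epoxy diol
Product: 18 (1S,3E,6RS,7E,11S)-1-[(2R)-3,3-dimethyloxiran-2-yl]-3,7,11-trimethyl-6-(phenylsulfonyl)trideca-3,7-diene-1,13-diyl diacetate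
Conditions: Ac2O (3 equiv), pyridine, DMAP (cat.), CH2Cl2, 0 °C to rt
Reagents that add atoms: acetic anhydride, CC(=O)OC(C)=O
Why: Both free hydroxyls (C15 and C2) are acetylated while the C3 oxygen is still locked in the oxirane, so the acetate pattern of the target needs no later differentiation.

Step 14
Reactants: 18 epoxy diene sulfone diacetate
Product: 20 (2S,3S,5S,9R,10S,13S)-2,15-diacetoxylabd-7-en-3-ol (3-OH and 2-OAc both equatorial), via titanium alkoxide 19 (not isolated)
Conditions: Cp2TiCl2 (3 equiv), Mn dust (8 equiv), THF (degassed), rt, slow addition of 18 (final 0.01 M); then 1 M HCl, 0 °C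
Reagents that add atoms: chlorobis(cyclopentadienyl)titanium Cp2TiCl, Cl[Ti](C1C=CC=C1)C1C=CC=C1 (made in the flask from Cp2TiCl2 and Mn; titanium in 19 only)
Why: Proposed new method: Cp2TiCl (trivalent titanium) gives one electron to the oxirane and cleaves its tertiary C4–O bond, so a C4 radical forms next to a C3 titanium alkoxide; this radical adds to C5 of the C5=C10 alkene (ring A, C4–C5 bond, 6-endo-trig), the tertiary C10 radical adds to C9 of the C8=C9 alkene (ring B, C9–C10 bond, 6-endo-trig), and the C8 radical expels PhSO2 from C7, which places the alkene at C7=C8 and is reduced to sulfinate by a second Cp2TiCl. The closest known reactions are the Cp2TiCl-mediated radical bicyclisation of epoxypolyprenes, which ends by hydride loss to an exocyclic alkene, and the radical allylation with allyl sulfones by addition and β-loss of the sulfonyl radical; joining the two in one cascade is the new element. C5, C10 and C9 come from the chair–chair array of the E,E-diene (trans ring fusion, C20 axial, C9 side chain equatorial), and the face of the C5=C10 alkene is chosen by the stored centres C3 and C2, whose O–Ti and OAc groups are both equatorial only in the array that leads to 20. The step needs 6-endo over 5-exo closure twice, secured by the methyl groups on C10 and C8 that block the exo carbons and make the endo radicals tertiary; it needs a C4 radical and not a C4 cation, so that the neighbouring C2 acetate cannot take part, which the one-electron opening secures; and it needs sulfonyl loss to outrun hydride loss, which the weak C7–S bond β to the radical is expected to secure for either C7 epimer.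

Step 15
Reactants: 20 equatorial 3-alcohol
Product: 21 (2S,5S,9R,10S,13S)-2,15-diacetoxylabd-7-en-3-one
Conditions: Dess–Martin periodinane, NaHCO3, CH2Cl2, rt
Reagents that add atoms: none
Why: Buffered Dess–Martin oxidation turns the hindered secondary alcohol into the ketone without touching the trisubstituted alkene or the acetates, and the equatorial 2-acetate is the stable epimer next to the carbonyl.

Step 16
Reactants: 21 2-acetoxy 3-ketone
Product: 22 (2S,3R,5S,9R,10S,13S)-2,15-diacetoxylabd-7-en-3-ol (target)
Conditions: LiBH(s-Bu)3 (1.2 equiv), THF, −78 °C; AcOH quench at −78 °C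
Reagents that add atoms: none
Why: The bulky trialkylborohydride cannot use the axial path past the syn-axial hydrogens at C1 and C5 and should attack equatorially, giving the axial 3-OH cis to the 2-OAc (3R), while the acetates survive at −78 °C and any acetyl migration would favour the equatorial 2-acetate.

**Compound list**

1 | ethyl 3-methylbut-2-enoate | CCOC(=O)C=C(C)C | starting material
2 | tert-butyl[(1-ethoxy-3-methylbuta-1,3-dien-1-yl)oxy]dimethylsilane | CCOC(=CC(C)=C)O[Si](C)(C)C(C)(C)C | intermediate
3 | 3-methylbut-2-enal | CC(C)=CC=O | starting material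
4 | ethyl (2E,5S)-5-hydroxy-3,7-dimethylocta-2,6-dienoate | CCOC(=O)/C=C(\C)C[C@H](O)C=C(C)C | intermediate
5 | ethyl (2E,5S)-5-[(2R)-3,3-dimethyloxiran-2-yl]-5-hydroxy-3-methylpent-2-enoate | CCOC(=O)/C=C(\C)C[C@H](O)[C@H]1OC1(C)C | intermediate
6 | ethyl (2E,5S)-5-[(tert-butyldimethylsilyl)oxy]-5-[(2R)-3,3-dimethyloxiran-2-yl]-3-methylpent-2-enoate | CCOC(=O)/C=C(\C)C[C@H](O[Si](C)(C)C(C)(C)C)[C@H]1OC1(C)C | intermediate
7 | (2E,5S)-5-[(tert-butyldimethylsilyl)oxy]-5-[(2R)-3,3-dimethyloxiran-2-yl]-3-methylpent-2-en-1-ol | OC/C=C(\C)C[C@H](O[Si](C)(C)C(C)(C)C)[C@H]1OC1(C)C | intermediate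
8 | methanesulfonate of 7 (not isolated) | CS(=O)(=O)OC/C=C(\C)C[C@H](O[Si](C)(C)C(C)(C)C)[C@H]1OC1(C)C | intermediate
9 | (2R)-2-[(1S,3E)-5-bromo-1-[(tert-butyldimethylsilyl)oxy]-3-methylpent-3-en-1-yl]-3,3-dimethyloxirane | BrC/C=C(\C)C[C@H](O[Si](C)(C)C(C)(C)C)[C@H]1OC1(C)C | intermediate
10 | (S)-citronellol, (3S)-3,7-dimethyloct-6-en-1-ol | OCC[C@@H](C)CCC=C(C)C | starting material
11 | tert-butyl{[(3S)-3,7-dimethyloct-6-en-1-yl]oxy}dimethylsilane | CC(C)(C)[Si](C)(C)OCC[C@@H](C)CCC=C(C)C | intermediate
12 | (2E,6S)-8-[(tert-butyldimethylsilyl)oxy]-2,6-dimethyloct-2-en-1-ol | CC(C)(C)[Si](C)(C)OCC[C@@H](C)CC/C=C(\C)CO | intermediate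
13 | {[(3S,6E)-8-bromo-3,7-dimethyloct-6-en-1-yl]oxy}(tert-butyl)dimethylsilane | CC(C)(C)[Si](C)(C)OCC[C@@H](C)CC/C=C(\C)CBr | intermediate
14 | tert-butyl{[(3S,6E)-3,7-dimethyl-8-(phenylsulfonyl)oct-6-en-1-yl]oxy}dimethylsilane | CC(C)(C)[Si](C)(C)OCC[C@@H](C)CC/C=C(\C)CS(=O)(=O)c1ccccc1 | intermediate
15 | α-lithio derivative of 14, lithium on the sulfone carbon (not isolated) | CC(C)(C)[Si](C)(C)OCC[C@@H](C)CC/C=C(\C)C([Li])S(=O)(=O)c1ccccc1 | intermediate
16 | (2R)-2-[(1S,3E,6RS,7E,11S)-1,13-bis[(tert-butyldimethylsilyl)oxy]-3,7,11-trimethyl-6-(phenylsulfonyl)trideca-3,7-dien-1-yl]-3,3-dimethyloxirane | CC(C)(C)[Si](C)(C)OCC[C@@H](C)CC/C=C(\C)C(C/C=C(\C)C[C@H](O[Si](C)(C)C(C)(C)C)[C@H]1OC1(C)C)S(=O)(=O)c2ccccc2 | intermediate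
17 | (1S,3E,6RS,7E,11S)-1-[(2R)-3,3-dimethyloxiran-2-yl]-3,7,11-trimethyl-6-(phenylsulfonyl)trideca-3,7-diene-1,13-diol | OCC[C@@H](C)CC/C=C(\C)C(C/C=C(\C)C[C@H](O)[C@H]1OC1(C)C)S(=O)(=O)c2ccccc2 | intermediate
18 | 1,13-diacetate of 17 | CC(=O)OCC[C@@H](C)CC/C=C(\C)C(C/C=C(\C)C[C@H](OC(C)=O)[C@H]1OC1(C)C)S(=O)(=O)c2ccccc2 | intermediate
19 | chlorobis(cyclopentadienyl)titanium 3-alkoxide of 20 (not isolated) | CC(=O)OCC[C@@H](C)CC[C@@H]1C(C)=CC[C@@H]2C(C)(C)[C@H](O[Ti](Cl)(C3C=CC=C3)C3C=CC=C3)[C@@H](OC(C)=O)C[C@@]12C | intermediate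
20 | (2S,3S,5S,9R,10S,13S)-2,15-diacetoxylabd-7-en-3-ol | CC(=O)OCC[C@@H](C)CC[C@@H]1C(C)=CC[C@@H]2C(C)(C)[C@H](O)[C@@H](OC(C)=O)C[C@@]12C | intermediate
21 | (2S,5S,9R,10S,13S)-2,15-diacetoxylabd-7-en-3-one | CC(=O)OCC[C@@H](C)CC[C@@H]1C(C)=CC[C@@H]2C(C)(C)C(=O)[C@@H](OC(C)=O)C[C@@]12C | intermediate
22 | (2S,3R,5S,9R,10S,13S)-2,15-diacetoxylabd-7-en-3-ol | CC(=O)OCC[C@@H](C)CC[C@@H]1C(C)=CC[C@@H]2C(C)(C)[C@@H](O)[C@@H](OC(C)=O)C[C@@]12C | target

**Step count and risks**

Total step count: 16. Longest linear sequence: 12 steps (steps 1–6, then 11–16); the citronellol branch (steps 7–10) joins at step 11.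

Steps most likely to fail:

1. Step 14 (new cascade). The C8 radical may lose a hydride or be reduced before the sulfonyl group leaves, the allyl sulfone may scramble by sulfonyl-radical chain transfer, or the C4 radical may be reduced before it cyclises. The fallback removes the sulfone before cyclisation and places the alkene afterwards by known steps. It sets out from 16. PdCl2(dppp)-catalysed hydride displacement of the allylic sulfone with LiBHEt3 (THF, −20 °C, position and geometry of the alkene retained) should give the sulfone-free bis-silyl ether (2R)-2-[(1S,3E,7E,11S)-1,13-bis[(tert-butyldimethylsilyl)oxy]-3,7,11-trimethyltrideca-3,7-dien-1-yl]-3,3-dimethyloxirane F1. Bu4NF/AcOH should then give the epoxy diol F2, and Ac2O/pyridine the epoxy diene diacetate F3. The established Cp2TiCl-mediated bicyclisation of epoxypolyprenes (Cp2TiCl2, Mn, THF), which ends by hydride loss toward the methyl group, should give the exocyclic alkene (2S,3S,5S,9R,10S,13S)-2,15-diacetoxylabd-8(17)-en-3-ol F4. Hydrogen-atom-transfer isomerisation with a chloro cobalt salen complex Co(salen)Cl (cat.) and PhSiH3 in benzene should move the 1,1-disubstituted alkene into the ring toward the C7 methylene. The fallback returns to the route at 20.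

2. Step 2. Enantiofacial control may be eroded by an uncatalysed background reaction, and α-attack of the dienol ether may compete with γ-attack. The fallback sets the carbinol by reduction instead, and sets out from 2 and 3. A BF3·OEt2-promoted vinylogous Mukaiyama aldol (CH2Cl2, −78 °C) should give racemic ethyl (2E)-5-hydroxy-3,7-dimethylocta-2,6-dienoate F5. Buffered Dess–Martin oxidation should give ethyl (2E)-3,7-dimethyl-5-oxoocta-2,6-dienoate F6. Corey–Bakshi–Shibata reduction with the (R)-2-methyl-oxazaborolidine and catecholborane (toluene, −78 °C), with the alkenyl group as the large substituent, should give the 5S alcohol. The fallback returns to the route at 4.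

3. Step 16. The hydride may attack the acetates, or the acetyl group may migrate from O2 to O3 in the cis alkoxide before the quench. The fallback gives up the acetates deliberately and restores them at the end, and sets out from 21. Excess LiBH(s-Bu)3 (THF, −78 to 0 °C) followed by K2CO3 in MeOH should give (2S,3R,5S,9R,10S,13S)-labd-7-ene-2,3,15-triol F7. Ac2O (2.2 equiv) in pyridine at 0 °C should then acetylate the primary C15 hydroxyl and the equatorial C2 hydroxyl, leaving the axial neopentyl C3 hydroxyl next to the gem-dimethyl carbon free. The fallback returns to the route at 22.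

**Further compounds**

F1 | step 14 | (2R)-2-[(1S,3E,7E,11S)-1,13-bis[(tert-butyldimethylsilyl)oxy]-3,7,11-trimethyltrideca-3,7-dien-1-yl]-3,3-dimethyloxirane | CC(C)(C)[Si](C)(C)OCC[C@@H](C)CC/C=C(\C)CC/C=C(\C)C[C@H](O[Si](C)(C)C(C)(C)C)[C@H]1OC1(C)C
F2 | step 14 | (1S,3E,7E,11S)-1-[(2R)-3,3-dimethyloxiran-2-yl]-3,7,11-trimethyltrideca-3,7-diene-1,13-diol | OCC[C@@H](C)CC/C=C(\C)CC/C=C(\C)C[C@H](O)[C@H]1OC1(C)C
F3 | step 14 | 1,13-diacetate of F2 | CC(=O)OCC[C@@H](C)CC/C=C(\C)CC/C=C(\C)C[C@H](OC(C)=O)[C@H]1OC1(C)C
F4 | step 14 | (2S,3S,5S,9R,10S,13S)-2,15-diacetoxylabd-8(17)-en-3-ol | CC(=O)OCC[C@@H](C)CC[C@@H]1C(=C)CC[C@@H]2C(C)(C)[C@H](O)[C@@H](OC(C)=O)C[C@@]12C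
F5 | step 2 | racemic ethyl (2E)-5-hydroxy-3,7-dimethylocta-2,6-dienoate | CCOC(=O)/C=C(\C)CC(O)C=C(C)C
F6 | step 2 | ethyl (2E)-3,7-dimethyl-5-oxoocta-2,6-dienoate | CCOC(=O)/C=C(\C)CC(=O)C=C(C)C
F7 | step 16 | (2S,3R,5S,9R,10S,13S)-labd-7-ene-2,3,15-triol | OCC[C@@H](C)CC[C@@H]1C(C)=CC[C@@H]2C(C)(C)[C@@H](O)[C@@H](O)C[C@@]12C
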